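**Retrosynthetic overview**
1. Acid chloride 1 supplies the trimethoxyphenyl ring and C2; it is carried through ethyl ketone 2 to α-bromo ketone 3, an enolonium (a2) equivalent whose α-carbon becomes C3 with its methyl group.
2. Vanillin 4 supplies ring A complete with O1, the 7-methoxy group and the 5-formyl group; no protecting groups are used.
3. Key disconnection C3–C3a: the normally nucleophilic ketone α-carbon (made electrophilic in 3) is joined to the normally nucleophilic ortho carbon of phenol 4, giving keto-phenol 5.
4. Second disconnection O1–C2: 5 closes to hemiketal 6 and loses water to give target 7 in the same flask.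
5. Ring order: both benzene rings are bought; the furan ring is the only ring formed, in the last step.

Assumption: the target SMILES has no stereocentre (the molecule is achiral), so there is no enantiomer to select and the route makes the compound exactly as drawn.

**Step 1**
Reactants: 1 3,4,5-trimethoxybenzoyl chloride
Product: 2 1-(3,4,5-trimethoxyphenyl)propan-1-one
Conditions: EtMgBr (1.2 equiv), Fe(acac)3 (3 mol %), THF, −78 °C, 20 min; aq. NH4Cl
Reagents that add atoms: ethylmagnesium bromide, CC[Mg]Br
Why: Iron-catalysed cross-coupling of a Grignard reagent with an acid chloride (Kochi–Fürstner-type acylation) is far faster at −78 °C than Grignard addition to the ketone formed, so the reaction stops at ketone 2; no stereocentre is formed.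

**Step 2**
Reactants: 2 1-(3,4,5-trimethoxyphenyl)propan-1-one
Product: 3 racemic 2-bromo-1-(3,4,5-trimethoxyphenyl)propan-1-one
Conditions: CuBr2 (2.1 equiv), EtOAc/CHCl3 1:1, reflux, 4 h; filter off CuBr
Reagents that add atoms: copper dibromide, Br[Cu]Br
Why: King–Ostrum α-bromination through the copper-bound enol brominates only the enolisable CH2 and spares the carbonyl-deactivated ring; the new stereocentre is racemic and is destroyed in step 3.

**Step 3**
Reactants: 3 racemic 2-bromo-1-(3,4,5-trimethoxyphenyl)propan-1-one; 4 vanillin (4-hydroxy-3-methoxybenzaldehyde)
Product: 7 ocophyllal B, via ortho-alkylated ketone 5 (not isolated), via cyclic hemiketal 6 (not isolated)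
Conditions: 4 (1.0 equiv), TiCl4 (1.5 equiv), CF3CH2OH, reflux (about 75 °C), slow addition of 3 (1.2 equiv), 8–12 h; then H2O/EtOAc work-up
Reagents that add atoms: none
Why: Friedel–Crafts-type ortho-alkylation of a titanium aryloxide by an α-halo ketone followed by cyclodehydration (a known one-flask benzofuran synthesis from phenols, here extended to a formyl-bearing guaiacol and a secondary α-bromo aryl ketone): the Ti–O bond blocks O-alkylation, the chelated bromo ketone 3, acting as an enolonium equivalent, is attacked at its α-carbon by the only free ortho carbon of 4 (C5) to give 5, which closes to 6 and dehydrates to the aromatic furan, so the racemic stereocentres of 3, 5 and 6 all vanish and achiral 7 results.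

**Compound list**
1 | 3,4,5-trimethoxybenzoyl chloride | COc1cc(C(=O)Cl)cc(OC)c1OC | starting material
2 | 1-(3,4,5-trimethoxyphenyl)propan-1-one | CCC(=O)c1cc(OC)c(OC)c(OC)c1 | intermediate
3 | racemic 2-bromo-1-(3,4,5-trimethoxyphenyl)propan-1-one | CC(Br)C(=O)c1cc(OC)c(OC)c(OC)c1 | intermediate
4 | vanillin (4-hydroxy-3-methoxybenzaldehyde) | COc1cc(C=O)ccc1O | starting material
5 | racemic 4-hydroxy-3-methoxy-5-[1-oxo-1-(3,4,5-trimethoxyphenyl)propan-2-yl]benzaldehyde (formed in the flask, not isolated) | CC(C(=O)c1cc(OC)c(OC)c(OC)c1)c1cc(C=O)cc(OC)c1O | intermediate
6 | 2-hydroxy-7-methoxy-3-methyl-2-(3,4,5-trimethoxyphenyl)-2,3-dihydro-1-benzofuran-5-carbaldehyde (racemic mixture of diastereomers, formed in the flask, not isolated) | CC1c2cc(C=O)cc(OC)c2OC1(O)c1cc(OC)c(OC)c(OC)c1 | intermediate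
7 | ocophyllal B, 7-methoxy-3-methyl-2-(3,4,5-trimethoxyphenyl)-1-benzofuran-5-carbaldehyde (achiral) | COc1cc(-c2oc3c(OC)cc(C=O)cc3c2C)cc(OC)c1OC | target

**Totals**
Total step count: 3. Longest linear sequence: 3 steps (1 → 2 → 3 → 7); vanillin 4 enters unprotected in step 3.

**Steps most likely to fail, with fallbacks**

Step 3 (highest risk). The ring of vanillin is deactivated by the para-formyl group and by titanium binding, so conversion may be low. O-alkylation or carbonyl-first attack would lead to the 2-methyl-3-aryl regioisomer. The regiochemistry should be checked by an NOE between the C3 methyl group and H-4 and by HMBC from that methyl to C3a. TiCl4 may also promote arylmethane formation at the aldehyde or 4-O-demethylation of the trimethoxyphenyl ring. The fallback sets out from ketone 2 and comes back to the route at target 7. It replaces the intermolecular alkylation by a tethered [3,3]-sigmatropic C–C bond formation, the oxygen analogue of the Fischer indole synthesis. Ketone 2 is condensed with NH2OH·HCl and NaOAc in refluxing EtOH to give (E)-1-(3,4,5-trimethoxyphenyl)propan-1-one oxime F1 (the minor Z isomer reacts alike). The oximate of F1 (KOtBu, DMSO, 25–60 °C) displaces fluoride from commercial 4-fluoro-3-methoxybenzaldehyde by nucleophilic aromatic substitution, para to the formyl group, to give 3-methoxy-4-({[1-(3,4,5-trimethoxyphenyl)propylidene]amino}oxy)benzaldehyde F2. Warming F2 in anhydrous HCl/dioxane (60–80 °C) tautomerises it to the ene-hydroxylamine. The [3,3] shift then breaks the weak N–O bond and joins the ketone α-carbon to the free ortho carbon of ring A. Rearomatisation, ring closure of the phenol onto the iminium carbon and loss of ammonia deliver 7. The tether fixes the regiochemistry (aryl at C2, methyl at C3), and the formyl group is tolerated because it only activates the fluoride displacement.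

Step 2 (moderate risk). The ring positions ortho and para to methoxy groups could be brominated, or the α-carbon could be brominated twice. The fallback sets out from ketone 2 and comes back at bromo ketone 3. Ketone 2 is converted with TMSOTf and Et3N in CH2Cl2 at 0 °C into (Z)-trimethyl{[1-(3,4,5-trimethoxyphenyl)prop-1-en-1-yl]oxy}silane F3. F3 is then treated with N-bromosuccinimide in THF at −78 to 0 °C. The preformed enol ether is far more nucleophilic than the arene and can take up only one bromine, so 3 is obtained cleanly.

Step 1 (lowest risk). Over-addition to the tertiary alcohol or iron-mediated reduction and homocoupling could lower the yield. The fallback sets out from acid chloride 1 and comes back at ketone 2. Acid chloride 1 is treated with N,O-dimethylhydroxylamine hydrochloride and Et3N in CH2Cl2 (0 °C to room temperature) to give N,3,4,5-tetramethoxy-N-methylbenzamide F4. F4 reacts with EtMgBr in THF at 0 °C through a magnesium-chelated tetrahedral intermediate that collapses to 2 only on aqueous HCl work-up, so over-addition cannot occur.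

**Further compounds**
F1 | step 3 | (E)-1-(3,4,5-trimethoxyphenyl)propan-1-one oxime | CC/C(=N\O)c1cc(OC)c(OC)c(OC)c1
F2 | step 3 | 3-methoxy-4-({[(E)-1-(3,4,5-trimethoxyphenyl)propylidene]amino}oxy)benzaldehyde | CC/C(=N\Oc1ccc(C=O)cc1OC)c1cc(OC)c(OC)c(OC)c1
F3 | step 2 | (Z)-trimethyl{[1-(3,4,5-trimethoxyphenyl)prop-1-en-1-yl]oxy}silane | C/C=C(\O[Si](C)(C)C)c1cc(OC)c(OC)c(OC)c1
F4 | step 1 | N,3,4,5-tetramethoxy-N-methylbenzamide | CON(C)C(=O)c1cc(OC)c(OC)c(OC)c1
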